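## Structural features

The target is an achiral tridepside: three benzene rings in a row, joined by two aryl ester bonds. Each ester runs from the carboxyl carbon of one ring to the oxygen para to the carboxyl of the next ring. Ring A is a 2,4,5-trihydroxy-6-methylbenzoyl unit, ring B a 2-hydroxy-6-methylbenzoyl unit acylated on O4, and ring C a 2-hydroxy-6-methylbenzoic acid acylated on O4. There are no stereocentres, so nothing has to be controlled in three dimensions.

Three groups are fragile. Both ester carbonyls are flanked by an ortho hydroxyl and an ortho methyl and transacylate or hydrolyse under base. The 1,2,4-trioxygenated ring A oxidises to a quinone in basic, aerated media. The free acid of ring C, with oxygen ortho and para to the carboxyl, decarboxylates in hot acid.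

The real difficulty is the differentiation of oxygens rather than the carbon skeleton: in each resorcinol-type ring only the para oxygen may be acylated, the acids to be coupled are di-ortho-substituted, and every protecting group must leave without ester cleavage. The key step exploits the fact that C3 to C6 of ring C, with O4 and the C6 methyl, are the C3 to C6 carbons, the 4-oxygen and the 6-methyl of 4-hydroxy-6-methyl-2-pyrone. That heterocycle has a single hydroxyl, so the ring A-B acyl group can be placed on O4 without a choice. C1 with its carboxyl and C2 with its oxygen come from a two-carbon alkyne, and the lactone bridge leaves as CO2.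

## Logic of the disconnections

22 from 21: the benzyl–oxygen bond of the ring C ester is cut. The acid of ring C is prone to decarboxylation and is best released last under neutral conditions. All Lewis-acid chemistry is thereby done on an ester. The forward step must leave the two aryl esters untouched, which hydrogenolysis does.

21 from 20: the four benzyl–oxygen bonds and the methyl–oxygen bond at ring C C2 are cut. One Lewis acid can take all five because the methyl ether sits ortho to an ester carbonyl and can be chelated. The forward step must cleave a methyl ether in the cold without opening either depside link and without benzylating the electron-rich rings.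

20 from 15 and 18: the ring C bonds C1–C6 and C2–C3 are cut and CO2 is put back as a lactone bridge. This replaces a tetrasubstituted benzoate whose two oxygens would have to be told apart by a pyrone with one oxygen and an alkyne that delivers C1, C2, the carboxyl and the 2-oxygen already in place. The forward step needs one regiochemistry and substrates that survive heating. For this reason the ynol ether is a methyl ether and the phenols of 15 are benzyl ethers.

15 from 12 and 13: the ester bond between the ring B carbonyl and pyrone O4 is cut. 13 offers only one hydroxyl, so no selectivity question arises. The forward step must acylate on oxygen and not on C3, and must avoid nucleophilic catalysts that would move the acyl group to carbon.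

18 from 16: the bond between the alkyne carbon and the carboxyl carbon is cut, which gives an acetylide and a chloroformate. The acetylide is traced to 16 by two eliminations. The forward step must make and use the acetylide 17 in one flask so that the volatile ynol ether is never isolated.

12 from 11, 10, and then 8 and 1: the carboxyl of ring B is carried as an aldehyde, so no ester protecting group has to be removed beside the depside link. The benzyl–oxygen bond at ring B C2 is cut next, then the ester bond between the ring A carbonyl and ring B O4. The forward acylation must choose the para hydroxyl of 1 over the chelated ortho hydroxyl, and the later benzylation must not disturb the new ester.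

8 from 7 and 5: the acid is traced to the aldehyde and the aryl–formyl bond is cut. This leaves a symmetric-looking tris-ether whose two free positions differ only in their neighbours. The forward formylation must go to the position flanked by methyl, not to the one between two ether oxygens.

5 from 4, 2 and 1: a benzyl–oxygen bond is cut, and the phenol oxygen is traced to a formyl group through an aryl migration that exchanges a C–C for a C–O bond. The formyl group of 1 thus marks the carbon that becomes C5–O of ring A, and 1 serves for both ring A and ring B. The forward oxidation must proceed by aryl and not by hydride migration.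

## Other disconnections considered

Alternative 1: Ring B is cut at B1–B2, B3–B4 and B4–B5 and is built on a ring C ester by a Danheiser benzannulation.
- **Forward step:** the ring C phenol benzyl 2-(benzyloxy)-4-hydroxy-6-methylbenzoate A4 is converted to the aryl 2-diazo-4-methyl-3-oxopent-4-enoate A2. Irradiation with ethoxyacetylene A3 should give, by Wolff rearrangement, (2+2) addition, four-electron ring opening and six-electron closure, the didepside A1.
- **In favour:** the reaction class is established, so no step needs invention; on precedent this alternative is better than the chosen plan. The two oxygens of ring B emerge differentiated (ether at B2, free phenol at B4), which equals the single-hydroxyl advantage of the pyrone.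
- **Against:** A2 is an activated aryl ester next to a ketone and an enone, and is open to acyl transfer and conjugate addition. A4 needs about three steps of oxygen differentiation. The ethyl ether of A1 must later be removed by the same kind of chelation-assisted dealkylation as in step 12, here on the central ring between two ester links. Ring A must still be attached to A1 by a hindered acylation with 9.
- **Comparison:** structurally both plans make one ring with its oxygens pre-differentiated. Mechanistically the alternative is a longer cascade but a known one. In step count it is expected to be equal or one to two steps longer.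

Alternative 2: The ester bond between ring B and ring C O4 and the B1–B6 bond are cut.
- **Forward step:** heating the dioxinone A6 with benzyl orsellinate A7 should release an acylketene that acylates the 4-hydroxyl of A7 to give the aryl trioxooctanoate A8. Aldol closure and dehydration then give the didepside A5.
- **In favour:** the chemistry is biomimetic and of a known type. Ester and ring are formed in one operation without a hindered acid chloride. No alkyl ether is left on ring B or C, so the end game after attaching ring A would be a single hydrogenolysis. On precedent, on the end game and probably on step count this alternative is the better one.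
- **Against:** A6 is a labile enolised polyketide that takes two to three steps to make. Ketene capture must choose between the two hydroxyls of A7. The aryloxy group of A8 is a good leaving group, so lactonisation to a hydroxypyrone with expulsion of A7 competes with the aldol. A5 has three free phenols, and acylation with 9 must pick the B4 hydroxyl among them.
- **Comparison:** the chosen plan answers each of these selectivity questions by construction and pays for it with an untested cycloaddition and one extra dealkylation. The alternative gives one ring and one ester per step, against one ring per step in the chosen plan.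

Alternative 3: Ring A is cut at A1–A2 and A5–A6.
- **Forward step:** the but-2-ynoate A10 of the ring B-C didepside phenol reacts as dienophile with the ketene-acetal diene A11. After 1,2-elimination of one acetal methoxy group and loss of the silyl group, the tridepside A9 results.
- **In favour:** the most crowded ring is made last on a preformed ester. The ring A–ring B ester thus comes from an unhindered alkynoic acid, which is better than the two hindered acyl chloride couplings of the chosen plan. The regiochemistry follows the established polarity of such dienes.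
- **Against:** a β-methyl alkynoate is a sluggish dienophile. A11 is hydrolytically labile and takes several steps. The aryl alkynoate is open to conjugate addition and acyl transfer. A9 again carries a methyl ether ortho to an ester, so the dealkylation liability is equal to that of the chosen plan. The ring B-C phenol needed for A10 requires full oxygen differentiation of two rings.
- **Comparison:** both plans rest on a polarity-matched cycloaddition that aromatises by loss of a small molecule. The alternative has better precedent, but it is expected to be several steps longer.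

Key step: step 11

Remark: 2,4-dihydroxy-6-methylbenzaldehyde (1) is taken as a purchasable compound; it is otherwise one Vilsmeier formylation away from orcinol, which would add one step.

Remark: the atom mapping of the key step was checked against the target; precursor 15, alkyne 18 and product 20 are mutually consistent and needed no correction.

## Route

Step 1
Reactants: 1 2,4-dihydroxy-6-methylbenzaldehyde
Product: 2 2,4-bis(benzyloxy)-6-methylbenzaldehyde
Conditions: BnBr (2.4 equiv), K2CO3, DMF, 60 °C
Reagents that add atoms: benzyl bromide, BrCc1ccccc1
Why: Williamson ether synthesis on both phenols; the chelated 2-hydroxyl needs warm DMF, and the molecule offers no other electrophile-sensitive site.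

Step 2
Reactants: 2 2,4-bis(benzyloxy)-6-methylbenzaldehyde
Product: 4 2,4-bis(benzyloxy)-6-methylphenol, via aryl formate 3 (not isolated)
Conditions: mCPBA, CH2Cl2, 0 °C → rt; then K2CO3 (cat.), MeOH, rt
Reagents that add atoms: 3-chloroperoxybenzoic acid (mCPBA), OOC(=O)c1cccc(Cl)c1
Why: Baeyer–Villiger (Dakin-type) oxidation; the ortho,para-dialkoxyaryl group migrates in the Criegee intermediate in preference to hydride, and the formate 3 is methanolysed to the phenol while the benzyl ethers stay inert.

Step 3
Reactants: 4 2,4-bis(benzyloxy)-6-methylphenol
Product: 5 1,2,5-tris(benzyloxy)-3-methylbenzene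
Conditions: BnBr, K2CO3, DMF, rt → 50 °C, Ar
Reagents that add atoms: benzyl bromide, BrCc1ccccc1
Why: Williamson ether synthesis; 4 is a hydroquinone monoether and is alkylated promptly under argon to forestall oxidation.

Step 4
Reactants: 5 1,2,5-tris(benzyloxy)-3-methylbenzene
Product: 7 2,4,5-tris(benzyloxy)-6-methylbenzaldehyde, via iminium chloride 6 (not isolated)
Conditions: POCl3, DMF, 0 → 70 °C; then H2O, rt
Reagents that add atoms: N,N-dimethylformamide, CN(C)C=O; water, O
Why: Vilsmeier–Haack formylation; both free positions are activated by the same two ether oxygens, but the bulky chloroiminium electrophile should prefer C4 (para to the C1 ether, flanked by methyl) over C6 (between two benzyloxy groups), as 3,5-dialkoxytoluenes do; water hydrolyses iminium 6.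

Step 5
Reactants: 7 2,4,5-tris(benzyloxy)-6-methylbenzaldehyde
Product: 8 2,4,5-tris(benzyloxy)-6-methylbenzoic acid
Conditions: NaClO2, NaH2PO4, 2-methyl-2-butene, t-BuOH/THF/H2O, rt
Reagents that add atoms: sodium chlorite, [Na+].[O-]Cl=O
Why: Pinnick oxidation; chlorite oxidises hindered, electron-rich aldehydes without touching benzyl ethers, and the alkene scavenges hypochlorous acid so that the ring is not chlorinated.

Step 6
Reactants: 8 2,4,5-tris(benzyloxy)-6-methylbenzoic acid; 1 2,4-dihydroxy-6-methylbenzaldehyde
Product: 10 4-formyl-3-hydroxy-5-methylphenyl 2,4,5-tris(benzyloxy)-6-methylbenzoate, via acid chloride 9 (not isolated)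
Conditions: (COCl)2, DMF (cat.), CH2Cl2, 0 °C → rt, evaporate; then 1 (1.1 equiv), Et3N, CH2Cl2, −20 °C → rt
Reagents that add atoms: none
Why: Acid chloride formation followed by phenol acylation; the 4-hydroxyl of 1 is the more acidic and is not held in the hydrogen bond to the formyl group that ties up the 2-hydroxyl, so one equivalent of 9 should acylate O4, the classical depside selectivity.

Step 7
Reactants: 10 4-formyl-3-hydroxy-5-methylphenyl 2,4,5-tris(benzyloxy)-6-methylbenzoate
Product: 11 3-(benzyloxy)-4-formyl-5-methylphenyl 2,4,5-tris(benzyloxy)-6-methylbenzoate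
Conditions: BnBr, K2CO3, DMF, 40 °C
Reagents that add atoms: benzyl bromide, BrCc1ccccc1
Why: Williamson ether synthesis with a mild carbonate base; the di-ortho-substituted aryl ester is sterically shielded and sits meta to the phenoxide, so no intramolecular acyl shift is possible.

Step 8
Reactants: 11 3-(benzyloxy)-4-formyl-5-methylphenyl 2,4,5-tris(benzyloxy)-6-methylbenzoate
Product: 12 2-(benzyloxy)-6-methyl-4-{[2,4,5-tris(benzyloxy)-6-methylbenzoyl]oxy}benzoic acid
Conditions: NaClO2, NaH2PO4, 2-methyl-2-butene, t-BuOH/THF/H2O, rt
Reagents that add atoms: sodium chlorite, [Na+].[O-]Cl=O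
Why: Pinnick oxidation under buffered, near-neutral conditions; the aryl ester and the benzyl ethers are inert, and the carboxyl appears without any deprotection next to the depside link.

Step 9
Reactants: 12 2-(benzyloxy)-6-methyl-4-{[2,4,5-tris(benzyloxy)-6-methylbenzoyl]oxy}benzoic acid; 13 4-hydroxy-6-methyl-2H-pyran-2-one
Product: 15 6-methyl-2-oxo-2H-pyran-4-yl 2-(benzyloxy)-6-methyl-4-{[2,4,5-tris(benzyloxy)-6-methylbenzoyl]oxy}benzoate, via acid chloride 14 (not isolated)
Conditions: (COCl)2, DMF (cat.), CH2Cl2, 0 °C → rt, evaporate; then 13, Et3N, CH2Cl2, −20 → 0 °C, no DMAP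
Reagents that add atoms: none
Why: O-acylation of a 4-hydroxy-2-pyrone (a vinylogous carboxylic acid) with an aroyl chloride and an amine base gives the 4-acyloxypyrone; leaving out nucleophilic catalysts avoids the known shift of the acyl group from oxygen to C3, and 14 has no α-hydrogen from which a ketene could form.

Step 10
Reactants: 16 chloroacetaldehyde dimethyl acetal
Product: 18 benzyl 3-methoxyprop-2-ynoate, via lithium methoxyacetylide 17 (not isolated)
Conditions: Et2NH, n-BuLi (3.1 equiv each), THF, −78 → 0 °C; then BnOCOCl, −78 °C
Reagents that add atoms: benzyl chloroformate, ClC(=O)OCc1ccccc1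
Why: Two successive eliminations (of methanol, then of hydrogen chloride) and deprotonation by three equivalents of lithium amide give acetylide 17 in the flask, so the volatile methoxyacetylene is never isolated; C-acylation of the acetylide by the chloroformate at low temperature gives the ynoate.

Step 11
Reactants: 15 6-methyl-2-oxo-2H-pyran-4-yl 2-(benzyloxy)-6-methyl-4-{[2,4,5-tris(benzyloxy)-6-methylbenzoyl]oxy}benzoate; 18 benzyl 3-methoxyprop-2-ynoate
Product: 20 benzyl 4-{[2-(benzyloxy)-6-methyl-4-{[2,4,5-tris(benzyloxy)-6-methylbenzoyl]oxy}benzoyl]oxy}-2-methoxy-6-methylbenzoate, via bridged lactone 19 (not isolated)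
Conditions: 18 (3 equiv), 1,2-dichlorobenzene, 150 °C, sealed tube, Ar
Reagents that add atoms: none
Why: Proposed new method: the 2-pyrone of 15 should act as a diene through C3=C4–C5=C6 and the polarised alkyne 18 as the two-electron partner in a thermal (4+2) cycloaddition; the closest known reaction type is the Diels–Alder/retro-Diels–Alder benzannulation of 4-alkoxy-6-methyl-2-pyrones with acetylenic esters, which also ends with loss of CO2, but a 3-alkoxypropiolate has not been paired with a 4-acyloxypyrone. Bond formation is expected to be asynchronous: pyrone C3, made nucleophilic by both the ring oxygen and the 4-oxygen, attacks the methoxy-bearing alkyne carbon (the electrophilic β-carbon of the ynoate), and the carbanion character developing next to the ester then closes onto the electrophilic C6. The resulting 2-oxabicyclo[2.2.2]octadienone 19 holds the two new bonds, ring C C2–C3 and C1–C6, and is not expected to persist at this temperature. Retro-(4+2) extrusion of CO2 from 19 aromatises the ring, so ring C closes as a six-membered carbocycle by an intermolecular cycloaddition followed by an irreversible fragmentation driven by aromaticity and entropy. No stereocentre is created in 20; the two bridgehead centres of 19 are transient and are erased on aromatisation. The selectivity needed is regiochemical (methoxy next to C3–H, ester next to the C6 methyl), and it is secured by the matched polarisation of the two partners, since the reversed orientation would pair two nucleophilic or two electrophilic termini. Chemoselectivity rests on three features: the methyl ynol ether has no β-hydrogen for a retro-ene fragmentation to a ketene, the di-ortho-substituted aroyl group of the vinylogous anhydride is shielded against acyl transfer, and the medium contains neither base nor nucleophile.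

Step 12
Reactants: 20 benzyl 4-{[2-(benzyloxy)-6-methyl-4-{[2,4,5-tris(benzyloxy)-6-methylbenzoyl]oxy}benzoyl]oxy}-2-methoxy-6-methylbenzoate
Product: 21 benzyl 2-hydroxy-4-{[2-hydroxy-6-methyl-4-{[2,4,5-trihydroxy-6-methylbenzoyl]oxy}benzoyl]oxy}-6-methylbenzoate
Conditions: BCl3, C6HMe5, CH2Cl2, −78 → 0 °C; then H2O
Reagents that add atoms: none
Why: Lewis-acid ether cleavage with pentamethylbenzene as a non-basic benzyl cation scavenger; aryl benzyl ethers should cleave at −78 °C, and the methyl ether ortho to the ester carbonyl through a six-membered boron chelate with chloride attack on the methyl group. The aryl esters and the benzyl ester are expected to persist in the cold; any acid formed by early loss of the benzyl ester is 22 itself and passes through step 13 unchanged.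

Step 13
Reactants: 21 benzyl 2-hydroxy-4-{[2-hydroxy-6-methyl-4-{[2,4,5-trihydroxy-6-methylbenzoyl]oxy}benzoyl]oxy}-6-methylbenzoate
Product: 22 2-hydroxy-4-{[2-hydroxy-6-methyl-4-{[2,4,5-trihydroxy-6-methylbenzoyl]oxy}benzoyl]oxy}-6-methylbenzoic acid (CNP0248995.0)
Conditions: H2 (1 atm), Pd/C, EtOAc/THF, rt; filter under Ar
Reagents that add atoms: none
Why: Hydrogenolysis of the benzyl ester on palladium on carbon is neutral, so the acid is released without decarboxylation or transesterification and the only by-product is volatile.

## Compound list

1 | 2,4-dihydroxy-6-methylbenzaldehyde | Cc1cc(O)cc(O)c1C=O | starting material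
2 | 2,4-bis(benzyloxy)-6-methylbenzaldehyde | Cc1cc(OCc2ccccc2)cc(OCc2ccccc2)c1C=O | intermediate
3 | 2,4-bis(benzyloxy)-6-methylphenyl formate (not isolated) | Cc1cc(OCc2ccccc2)cc(OCc2ccccc2)c1OC=O | intermediate
4 | 2,4-bis(benzyloxy)-6-methylphenol | Cc1cc(OCc2ccccc2)cc(OCc2ccccc2)c1O | intermediate
5 | 1,2,5-tris(benzyloxy)-3-methylbenzene | Cc1cc(OCc2ccccc2)cc(OCc2ccccc2)c1OCc1ccccc1 | intermediate
6 | N-{[2,4,5-tris(benzyloxy)-6-methylphenyl]methylidene}-N-methylmethanaminium chloride (not isolated) | Cc1c(C=[N+](C)C)c(OCc2ccccc2)cc(OCc2ccccc2)c1OCc1ccccc1.[Cl-] | intermediate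
7 | 2,4,5-tris(benzyloxy)-6-methylbenzaldehyde | Cc1c(C=O)c(OCc2ccccc2)cc(OCc2ccccc2)c1OCc1ccccc1 | intermediate
8 | 2,4,5-tris(benzyloxy)-6-methylbenzoic acid | Cc1c(C(=O)O)c(OCc2ccccc2)cc(OCc2ccccc2)c1OCc1ccccc1 | intermediate
9 | 2,4,5-tris(benzyloxy)-6-methylbenzoyl chloride (not isolated) | Cc1c(C(=O)Cl)c(OCc2ccccc2)cc(OCc2ccccc2)c1OCc1ccccc1 | intermediate
10 | 4-formyl-3-hydroxy-5-methylphenyl 2,4,5-tris(benzyloxy)-6-methylbenzoate | Cc1cc(OC(=O)c2c(C)c(OCc3ccccc3)c(OCc3ccccc3)cc2OCc2ccccc2)cc(O)c1C=O | intermediate
11 | 3-(benzyloxy)-4-formyl-5-methylphenyl 2,4,5-tris(benzyloxy)-6-methylbenzoate | Cc1cc(OC(=O)c2c(C)c(OCc3ccccc3)c(OCc3ccccc3)cc2OCc2ccccc2)cc(OCc2ccccc2)c1C=O | intermediate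
12 | 2-(benzyloxy)-6-methyl-4-{[2,4,5-tris(benzyloxy)-6-methylbenzoyl]oxy}benzoic acid | Cc1cc(OC(=O)c2c(C)c(OCc3ccccc3)c(OCc3ccccc3)cc2OCc2ccccc2)cc(OCc2ccccc2)c1C(=O)O | intermediate
13 | 4-hydroxy-6-methyl-2H-pyran-2-one | Cc1cc(O)cc(=O)o1 | starting material
14 | 2-(benzyloxy)-6-methyl-4-{[2,4,5-tris(benzyloxy)-6-methylbenzoyl]oxy}benzoyl chloride (not isolated) | Cc1cc(OC(=O)c2c(C)c(OCc3ccccc3)c(OCc3ccccc3)cc2OCc2ccccc2)cc(OCc2ccccc2)c1C(=O)Cl | intermediate
15 | 6-methyl-2-oxo-2H-pyran-4-yl 2-(benzyloxy)-6-methyl-4-{[2,4,5-tris(benzyloxy)-6-methylbenzoyl]oxy}benzoate | Cc1cc(OC(=O)c2c(C)cc(OC(=O)c3c(C)c(OCc4ccccc4)c(OCc4ccccc4)cc3OCc3ccccc3)cc2OCc2ccccc2)cc(=O)o1 | intermediate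
16 | chloroacetaldehyde dimethyl acetal (2-chloro-1,1-dimethoxyethane) | COC(CCl)OC | starting material
17 | lithium methoxyacetylide (not isolated) | COC#[C-].[Li+] | intermediate
18 | benzyl 3-methoxyprop-2-ynoate | COC#CC(=O)OCc1ccccc1 | intermediate
19 | benzyl 5-{[2-(benzyloxy)-6-methyl-4-{[2,4,5-tris(benzyloxy)-6-methylbenzoyl]oxy}benzoyl]oxy}-8-methoxy-1-methyl-3-oxo-2-oxabicyclo[2.2.2]octa-5,7-diene-7-carboxylate (racemic; the two bridgeheads are its only stereocentres and their relative configuration is fixed by the bicycle; not isolated) | O=C1OC2(C)C=C(OC(=O)c3c(C)cc(OC(=O)c4c(C)c(OCc5ccccc5)c(OCc5ccccc5)cc4OCc4ccccc4)cc3OCc3ccccc3)C1C(OC)=C2C(=O)OCc1ccccc1 | intermediate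
20 | benzyl 4-{[2-(benzyloxy)-6-methyl-4-{[2,4,5-tris(benzyloxy)-6-methylbenzoyl]oxy}benzoyl]oxy}-2-methoxy-6-methylbenzoate | COc1cc(OC(=O)c2c(C)cc(OC(=O)c3c(C)c(OCc4ccccc4)c(OCc4ccccc4)cc3OCc3ccccc3)cc2OCc2ccccc2)cc(C)c1C(=O)OCc1ccccc1 | intermediate
21 | benzyl 2-hydroxy-4-{[2-hydroxy-6-methyl-4-{[2,4,5-trihydroxy-6-methylbenzoyl]oxy}benzoyl]oxy}-6-methylbenzoate | Cc1cc(OC(=O)c2c(C)cc(OC(=O)c3c(O)cc(O)c(O)c3C)cc2O)cc(O)c1C(=O)OCc1ccccc1 | intermediate
22 | 2-hydroxy-4-{[2-hydroxy-6-methyl-4-{[2,4,5-trihydroxy-6-methylbenzoyl]oxy}benzoyl]oxy}-6-methylbenzoic acid (CNP0248995.0; achiral) | Cc1cc(OC(=O)c2c(C)cc(OC(=O)c3c(O)cc(O)c(O)c3C)cc2O)cc(O)c1C(=O)O | target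

## Step count and least certain steps

Total step count: 13. Longest linear sequence: 12 steps (steps 1 to 9, then 11, 12 and 13); step 10 is a one-step side branch.

**Step 11 (key step).**
- **Risk:** the cycloaddition may be too slow at temperatures that the vinylogous anhydride tolerates. Acyl transfer from the pyrone oxygen, migration of the acyl group to C3, or thermal decay of the ynol ether could then outrun it. Erosion of the regiochemistry through a less polarised transition state is the second possibility.
- **Fallback (known chemistry):** it sets out from acid 12, which is converted to chloride 14 as in step 9. Orsellinic acid F1 is esterified with benzyl bromide and KHCO3 in DMF to give benzyl 2,4-dihydroxy-6-methylbenzoate F2. F2 is acylated by 14 at its unchelated 4-hydroxyl (Et3N, CH2Cl2) to give benzyl 4-{[2-(benzyloxy)-6-methyl-4-{[2,4,5-tris(benzyloxy)-6-methylbenzoyl]oxy}benzoyl]oxy}-2-hydroxy-6-methylbenzoate F3. Hydrogenolysis (H2, Pd/C) should then remove all five benzyl groups and rejoin the route at 22.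
- **Scope:** this gives up the pyrone construction of ring C for a classical depside coupling. It also answers a failure of step 9.

**Step 4.**
- **Risk:** loss of regiocontrol, with formylation at the position between the two benzyloxy groups, or partial debenzylation in the acidic medium.
- **Fallback:** it sets out from 1. Elbs persulfate oxidation (K2S2O8, aqueous NaOH, then warm dilute HCl) hydroxylates the position para to the 2-hydroxyl and ortho to the 4-hydroxyl. It passes through potassium 3-formyl-4,6-dihydroxy-2-methylphenyl sulfate F4 to 2,4,5-trihydroxy-6-methylbenzaldehyde F5. Tribenzylation (BnBr, K2CO3, DMF, Ar) then rejoins the route at 7.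
- **Trade-off:** the regiochemistry is set by the para rule of the Elbs reaction, at the price of a lower-yielding oxidation.

**Step 7.**
- **Risk:** ester cleavage or intermolecular acyl scrambling by phenoxide or carbonate during the slow alkylation of the hydrogen-bonded phenol.
- **Fallback:** it sets out from 1 and attaches ring A only after ring B carries its benzyl ether.
  - Selective 4-O-allylation (allyl bromide, K2CO3, acetone, rt) gives 4-(allyloxy)-2-hydroxy-6-methylbenzaldehyde F6.
  - Benzylation gives 4-(allyloxy)-2-(benzyloxy)-6-methylbenzaldehyde F7.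
  - Deallylation with Pd(PPh3)4 and morpholine gives 2-(benzyloxy)-4-hydroxy-6-methylbenzaldehyde F8.
  - Acylation of F8 with chloride 9 (Et3N, CH2Cl2) rejoins the route at 11.

**Step 12.**
- **Risk:** Lewis-acid cleavage of a depside link, C-benzylation of the electron-rich rings by benzyl cations that escape the scavenger, or incomplete cleavage of the methyl ether.
- **Fallback:** it sets out from 20 and reverses the order of the end game. Hydrogenolysis (H2, Pd/C, THF) first removes all five benzyl groups under neutral conditions and gives 4-{[2-hydroxy-6-methyl-4-{[2,4,5-trihydroxy-6-methylbenzoyl]oxy}benzoyl]oxy}-2-methoxy-6-methylbenzoic acid F9. Only the chelated methyl ether is then left for BCl3 (CH2Cl2, −78 → 0 °C), which rejoins the route at 22.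

## Further compounds

F1 | step 11 | orsellinic acid (2,4-dihydroxy-6-methylbenzoic acid) | Cc1cc(O)cc(O)c1C(=O)O
F2 | step 11 | benzyl 2,4-dihydroxy-6-methylbenzoate | Cc1cc(O)cc(O)c1C(=O)OCc1ccccc1
F3 | step 11 | benzyl 4-{[2-(benzyloxy)-6-methyl-4-{[2,4,5-tris(benzyloxy)-6-methylbenzoyl]oxy}benzoyl]oxy}-2-hydroxy-6-methylbenzoate | Cc1cc(OC(=O)c2c(C)cc(OC(=O)c3c(C)c(OCc4ccccc4)c(OCc4ccccc4)cc3OCc3ccccc3)cc2OCc2ccccc2)cc(O)c1C(=O)OCc1ccccc1
F4 | step 4 | potassium 3-formyl-4,6-dihydroxy-2-methylphenyl sulfate | Cc1c(C=O)c(O)cc(O)c1OS(=O)(=O)[O-].[K+]
F5 | step 4 | 2,4,5-trihydroxy-6-methylbenzaldehyde | Cc1c(C=O)c(O)cc(O)c1O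
F6 | step 7 | 4-(allyloxy)-2-hydroxy-6-methylbenzaldehyde | Cc1cc(OCC=C)cc(O)c1C=O
F7 | step 7 | 4-(allyloxy)-2-(benzyloxy)-6-methylbenzaldehyde | Cc1cc(OCC=C)cc(OCc2ccccc2)c1C=O
F8 | step 7 | 2-(benzyloxy)-4-hydroxy-6-methylbenzaldehyde | Cc1cc(O)cc(OCc2ccccc2)c1C=O
F9 | step 12 | 4-{[2-hydroxy-6-methyl-4-{[2,4,5-trihydroxy-6-methylbenzoyl]oxy}benzoyl]oxy}-2-methoxy-6-methylbenzoic acid | COc1cc(OC(=O)c2c(C)cc(OC(=O)c3c(O)cc(O)c(O)c3C)cc2O)cc(C)c1C(=O)O
A1 | alternative 1 | benzyl 2-(benzyloxy)-4-[(2-ethoxy-4-hydroxy-6-methylbenzoyl)oxy]-6-methylbenzoate | CCOc1cc(O)cc(C)c1C(=O)Oc1cc(C)c(C(=O)OCc2ccccc2)c(OCc2ccccc2)c1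
A2 | alternative 1 | 3-(benzyloxy)-4-[(benzyloxy)carbonyl]-5-methylphenyl 2-diazo-4-methyl-3-oxopent-4-enoate | CC(=C)C(=O)C(=[N+]=[N-])C(=O)Oc1cc(C)c(C(=O)OCc2ccccc2)c(OCc2ccccc2)c1
A3 | alternative 1 | ethoxyacetylene | CCOC#C
A4 | alternative 1 | benzyl 2-(benzyloxy)-4-hydroxy-6-methylbenzoate | Cc1cc(O)cc(OCc2ccccc2)c1C(=O)OCc1ccccc1
A5 | alternative 2 | benzyl 4-[(2,4-dihydroxy-6-methylbenzoyl)oxy]-2-hydroxy-6-methylbenzoate | Cc1cc(O)cc(O)c1C(=O)Oc1cc(C)c(C(=O)OCc2ccccc2)c(O)c1
A6 | alternative 2 | 6-(2,4-dioxopentyl)-2,2-dimethyl-4H-1,3-dioxin-4-one | CC(=O)CC(=O)CC1=CC(=O)OC(C)(C)O1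
A7 | alternative 2 | benzyl orsellinate (benzyl 2,4-dihydroxy-6-methylbenzoate) | Cc1cc(O)cc(O)c1C(=O)OCc1ccccc1
A8 | alternative 2 | benzyl 2-hydroxy-6-methyl-4-[(3,5,7-trioxooctanoyl)oxy]benzoate | CC(=O)CC(=O)CC(=O)CC(=O)Oc1cc(C)c(C(=O)OCc2ccccc2)c(O)c1
A9 | alternative 3 | benzyl 2-(benzyloxy)-4-{[2-(benzyloxy)-4-{[5-(benzyloxy)-4-hydroxy-2-methoxy-6-methylbenzoyl]oxy}-6-methylbenzoyl]oxy}-6-methylbenzoate | COc1cc(O)c(OCc2ccccc2)c(C)c1C(=O)Oc1cc(C)c(C(=O)Oc2cc(C)c(C(=O)OCc3ccccc3)c(OCc3ccccc3)c2)c(OCc2ccccc2)c1
A10 | alternative 3 | benzyl 2-(benzyloxy)-4-{[2-(benzyloxy)-4-(but-2-ynoyloxy)-6-methylbenzoyl]oxy}-6-methylbenzoate | CC#CC(=O)Oc1cc(C)c(C(=O)Oc2cc(C)c(C(=O)OCc3ccccc3)c(OCc3ccccc3)c2)c(OCc2ccccc2)c1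
A11 | alternative 3 | 4-(benzyloxy)-1,1-dimethoxy-3-[(trimethylsilyl)oxy]buta-1,3-diene (C3=C4 geometry not fixed) | COC(OC)=CC(O[Si](C)(C)C)=COCc1ccccc1
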